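**Plan**

- Labels: ring A is the isobutyryl ring, its positions given in words (position 1 side chain, positions 2, 4 and 6 OH, position 3 bridge, position 5 isobutyryl). Ring B is the acetyl ring (B1 bridge, B2 OH, B3 acetyl, B4 OH, B5 CH3, B6 OCH3). C7 is the CH2 between position 3 of ring A and B1.
- Enabling feature: on ring B the carbon substituent C7 (on B1) and the hydroxyl oxygen (on B2) are ortho neighbours, and B1 has the B6 methoxy on its other side. An aryne B1≡B2 can therefore receive the B1–C7 and B2–O bonds in one event from a ring A carboxylic acid, with the B6 methoxy fixing the orientation.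
- Retrosynthetic cuts, in order: the allylic alcohol back to a prenyl group (bond from position 1 of ring A to the side chain), the ring A–isobutyryl bond, the B3–acetyl bond, then B1–C7 and B2–O together, C7 being the carboxyl carbon of 2,4,6-tris(benzyloxy)benzoic acid.
- Forward order: both benzene rings are bought and no ring is formed. The aryne precursor (3 steps) and the acid (2 steps, formylation of 1,3,5-tris(benzyloxy)benzene and oxidation) are joined in step 6. C7=O is then reduced to CH2, acetyl is placed on B3 through the B2 phenol, isobutyryl goes onto ring A, BCl3 frees the phenols and B4–OH, and the side chain is built on position 1 of ring A.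
- Stereochemistry: the single stereocentre (R) comes from Shi epoxidation of the prenyl olefin with the D-fructose-derived ketone. It is kept in the epoxide-to-allylic-alcohol isomerisation, which breaks the other C–O bond.

Key step: step 6

Remark on the chemistry: the [C@H] of the target is read as R (OH > isopropenyl > ArCH2 > H).

**Route**

Step 1
Reactants: 1 2,6-dimethoxytoluene
Product: 3 3,5-dimethoxy-4-methylphenol, via arylboronic pinacol ester 2 (not isolated)
Conditions: [Ir(OMe)(cod)]2 (1.5 mol %), 4,4'-di-tert-butyl-2,2'-bipyridine (3 mol %), HBpin, THF, 80 °C; then NaOH, 30% H2O2, THF–H2O, 0 °C → rt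
Reagents that add atoms: pinacolborane [H]B1OC(C)(C)C(C)(C)O1 (boron of 2 only); hydrogen peroxide OO
Why: sterically governed iridium-catalysed C–H borylation should take the only C–H with no ortho substituent (para to the methyl), and the boronate is oxidised to the phenol in the same flask (borylation–oxidation).

Step 2
Reactants: 3 3,5-dimethoxy-4-methylphenol
Product: 4 2-bromo-3,5-dimethoxy-4-methylphenol
Conditions: NBS (1.0 equiv), CH2Cl2, −78 → 0 °C
Reagents that add atoms: N-bromosuccinimide O=C1CCC(=O)N1Br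
Why: electrophilic bromination of a phenol whose para position is blocked and whose two ortho positions are equivalent, so one equivalent should give the monobromide.

Step 3
Reactants: 4 2-bromo-3,5-dimethoxy-4-methylphenol
Product: 7 3,5-dimethoxy-4-methyl-2-(trimethylsilyl)phenyl trifluoromethanesulfonate, via aryl trimethylsilyl ether 5 (not isolated), via lithium 2-silylphenolate 6 (not isolated)
Conditions: HN(SiMe3)2, THF, 65 °C, then evaporation; n-BuLi, THF, −78 °C; Tf2O, −78 → 0 °C
Reagents that add atoms: hexamethyldisilazane C[Si](C)(C)N[Si](C)(C)C; n-butyllithium [Li]CCCC (lithium of 6 only); trifluoromethanesulfonic anhydride O=S(=O)(OS(=O)(=O)C(F)(F)F)C(F)(F)F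
Why: bromine–lithium exchange on the O-silyl ether triggers the 1,3 O→C silyl shift (retro-Brook) and the freed phenolate is triflated, the standard one-flask route from o-bromophenols to 2-silylaryl triflates.

Step 4
Reactants: 8 1,3,5-tris(benzyloxy)benzene
Product: 10 2,4,6-tris(benzyloxy)benzaldehyde, via aryl iminium salt 9 (not isolated)
Conditions: POCl3 (1.5 equiv), DMF, 0 → 60 °C; then aq. NaOAc, rt
Reagents that add atoms: N,N-dimethylformamide CN(C)C=O; phosphoryl chloride O=P(Cl)(Cl)Cl (counter-ion of 9 only); water O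
Why: Vilsmeier–Haack formylation of a phloroglucinol triether, whose three free ring positions are equivalent and which is deactivated against a second attack once the iminium group is in place; buffered hydrolysis releases the aldehyde and leaves the benzyl ethers alone.

Step 5
Reactants: 10 2,4,6-tris(benzyloxy)benzaldehyde
Product: 11 2,4,6-tris(benzyloxy)benzoic acid
Conditions: NaClO2, NaH2PO4, 2-methylbut-2-ene (excess), t-BuOH–THF–H2O, 0 °C → rt
Reagents that add atoms: sodium chlorite [Na+].[O-]Cl=O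
Why: Pinnick oxidation, in which chlorous acid adds to the aldehyde and fragments to the acid and HOCl; the alkene traps HOCl before it can chlorinate the electron-rich ring, and the near-neutral medium avoids acid-induced decarboxylation of the 2,6-dialkoxybenzoic acid.

Step 6
Reactants: 7 3,5-dimethoxy-4-methyl-2-(trimethylsilyl)phenyl trifluoromethanesulfonate; 11 2,4,6-tris(benzyloxy)benzoic acid (1.2 equiv)
Product: 13 (6-hydroxy-2,4-dimethoxy-3-methylphenyl)[2,4,6-tris(benzyloxy)phenyl]methanone, via 3,5-dimethoxy-4-methylbenzyne 12 (not isolated)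
Conditions: CsF (4 equiv), THF, 125 °C, sealed tube; aq. NH4Cl
Reagents that add atoms: none
Why: Fluoride removes the silyl group and triflate leaves, giving the aryne B1≡B2; the caesium carboxylate of 11 adds through oxygen to B2, the aryne carbon remote from the B6 methoxy, so the aryl anion sits on B1 where the neighbouring C–O bond stabilises it. That anion attacks the adjacent ester carbonyl through a four-membered benzoxete alkoxide, which opens to the B2 phenoxide and the diaryl ketone, a net insertion of the aryne into the C(acyl)–O bond. The closest known reaction is the CsF-promoted insertion of 2-silylaryl triflates into the C–O bond of aromatic carboxylic acids in hot THF, which gives o-hydroxyaryl ketones. No ring closes and no stereocentre forms; B2–O and B1–C7 are made together. The step needs oxygen to add at B2 and not B1, which the B6 methoxy and the unsubstituted B3 side secure, and it needs acyl transfer to outrun protonation of the aryl anion, which the aprotic medium, the temperature and the intramolecular shift favour. Because the rings enter in different roles (aryne and acid, the acid in slight excess), no symmetrical coupling product can arise.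

Step 7
Reactants: 13 (6-hydroxy-2,4-dimethoxy-3-methylphenyl)[2,4,6-tris(benzyloxy)phenyl]methanone
Product: 15 3,5-dimethoxy-4-methyl-2-{[2,4,6-tris(benzyloxy)phenyl]methyl}phenol, via aryl ethyl carbonate 14 (not isolated)
Conditions: ClCO2Et, Et3N, THF, 0 °C; then NaBH4, H2O, 0 °C → rt
Reagents that add atoms: ethyl chloroformate CCOC(Cl)=O (carbonate of 14 only)
Why: hydride addition to the ketone of the o-carbonate is followed by carbonate transfer and loss to an o-quinone methide that takes a second hydride, the usual deoxygenation of o-hydroxyaryl ketones to o-alkylphenols.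

Step 8
Reactants: 15 3,5-dimethoxy-4-methyl-2-{[2,4,6-tris(benzyloxy)phenyl]methyl}phenol
Product: 16 2-iodo-3,5-dimethoxy-4-methyl-6-{[2,4,6-tris(benzyloxy)phenyl]methyl}phenol
Conditions: I2 (1.05 equiv), NaHCO3, THF–H2O, 0 °C
Reagents that add atoms: iodine II
Why: iodine under mild base iodinates through the phenol/phenolate, so substitution should occur at B3, the only free position of ring B, and not on the neutral triether ring A.

Step 9
Reactants: 16 2-iodo-3,5-dimethoxy-4-methyl-6-{[2,4,6-tris(benzyloxy)phenyl]methyl}phenol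
Product: 17 2-iodo-3,5-dimethoxy-4-methyl-6-{[2,4,6-tris(benzyloxy)phenyl]methyl}phenyl acetate
Conditions: Ac2O, pyridine, DMAP (cat.), CH2Cl2, rt
Reagents that add atoms: acetic anhydride CC(=O)OC(C)=O
Why: DMAP-catalysed O-acetylation; the acetate keeps the B2 oxygen from chelating the future acetyl carbonyl, so that the Lewis-acid demethylation of step 12 is directed to B4, and it shields the phenol in steps 10 and 11.

Step 10
Reactants: 17 2-iodo-3,5-dimethoxy-4-methyl-6-{[2,4,6-tris(benzyloxy)phenyl]methyl}phenyl acetate; 18 tributyl(1-ethoxyethenyl)stannane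
Product: 20 2-acetyl-3,5-dimethoxy-4-methyl-6-{[2,4,6-tris(benzyloxy)phenyl]methyl}phenyl acetate, via 1-ethoxyvinyl arene 19 (not isolated)
Conditions: PdCl2(PPh3)2 (5 mol %), toluene, 100 °C; then HCl (1 M), THF, rt
Reagents that add atoms: water O
Why: Stille coupling of the aryl iodide with the α-ethoxyvinyl stannane (an acetyl anion equivalent) and mild hydrolysis of the enol ether should place the acetyl group on B3 without touching esters or benzyl ethers.

Step 11
Reactants: 20 2-acetyl-3,5-dimethoxy-4-methyl-6-{[2,4,6-tris(benzyloxy)phenyl]methyl}phenyl acetate; 21 2-methylpropanoic acid (isobutyric acid)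
Product: 22 2-acetyl-3,5-dimethoxy-4-methyl-6-{[2,4,6-tris(benzyloxy)-3-(2-methylpropanoyl)phenyl]methyl}phenyl acetate
Conditions: (CF3CO)2O, CH2Cl2, 0 °C → rt; aq. NaHCO3
Reagents that add atoms: none
Why: Friedel–Crafts acylation by the mixed trifluoroacetic anhydride needs no metal Lewis acid, so the benzyl ethers survive; ring B is fully substituted, the two free positions of ring A are equivalent, and the first acyl group deactivates against a second.

Step 12
Reactants: 22 2-acetyl-3,5-dimethoxy-4-methyl-6-{[2,4,6-tris(benzyloxy)-3-(2-methylpropanoyl)phenyl]methyl}phenyl acetate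
Product: 24 1-{3-[(3-acetyl-2,4-dihydroxy-6-methoxy-5-methylphenyl)methyl]-2,4,6-trihydroxyphenyl}-2-methylpropan-1-one, via B2 monoacetate 23 (not isolated)
Conditions: BCl3 (excess), C6HMe5, CH2Cl2, −78 → 0 °C; H2O; then K2CO3, MeOH, rt, under argon
Reagents that add atoms: none
Why: BCl3 with pentamethylbenzene as cation trap cleaves the three aryl benzyl ethers at low temperature and, with B2 held as a non-chelating acetate, boron bridges the acetyl carbonyl and the B4 methoxy so that only this methyl ether is cleaved (B6–OCH3 has no carbonyl neighbour); methanolysis then removes the acetate.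

Step 13
Reactants: 24 1-{3-[(3-acetyl-2,4-dihydroxy-6-methoxy-5-methylphenyl)methyl]-2,4,6-trihydroxyphenyl}-2-methylpropan-1-one; 25 1-bromo-3-methylbut-2-ene (prenyl bromide, 1.1 equiv)
Product: 26 1-{3-[(3-acetyl-2,4-dihydroxy-6-methoxy-5-methylphenyl)methyl]-2,4,6-trihydroxy-5-(3-methylbut-2-en-1-yl)phenyl}-2-methylpropan-1-one
Conditions: KOH (5% aq.), 0 °C; acidic work-up
Reagents that add atoms: none
Why: C-alkylation of an acylphloroglucinol anion in water, where hydrogen bonding to the oxygens favours reaction through carbon, should occur at position 1 of ring A, the only unsubstituted ring carbon.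

Step 14
Reactants: 26 the prenylated pentaphenol
Product: 27 1-{3-{[3-acetyl-6-methoxy-2,4-bis(methoxymethoxy)-5-methylphenyl]methyl}-2,4,6-tris(methoxymethoxy)-5-(3-methylbut-2-en-1-yl)phenyl}-2-methylpropan-1-one
Conditions: NaH, MOMCl, DMF, 0 °C → rt
Reagents that add atoms: chloromethyl methyl ether COCCl
Why: O-alkylation of all five sodium phenoxides (which also breaks the hydrogen bonds to the ketones) gives small acetal groups that withstand base, peroxide and amide bases and keep the ortho oxygens from opening the later epoxide.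

Step 15
Reactants: 27 the penta-MOM prenyl compound
Product: 28 1-{3-{[3-acetyl-6-methoxy-2,4-bis(methoxymethoxy)-5-methylphenyl]methyl}-5-{[(2R)-3,3-dimethyloxiran-2-yl]methyl}-2,4,6-tris(methoxymethoxy)phenyl}-2-methylpropan-1-one
Conditions: D-fructose-derived Shi ketone (1,2:4,5-di-O-isopropylidene-β-D-erythro-2,3-hexodiulo-2,6-pyranose, 30 mol %), KHSO5 (as its triple salt), K2CO3, Bu4NHSO4, Na2B4O7 buffer, MeCN–CH2(OMe)2–H2O, 0 °C
Reagents that add atoms: potassium peroxymonosulfate [K+].OOS([O-])(=O)=O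
Why: Shi epoxidation, in which the chiral dioxirane transfers oxygen to the trisubstituted olefin through a spiro transition state; for R–CH=C(CH3)2 olefins the D-fructose-derived ketone is expected to give the (R)-epoxide (reagent control).

Step 16
Reactants: 28 the (R)-epoxide
Product: 29 1-{3-{[3-acetyl-6-methoxy-2,4-bis(methoxymethoxy)-5-methylphenyl]methyl}-5-[(2R)-2-hydroxy-3-methylbut-3-en-1-yl]-2,4,6-tris(methoxymethoxy)phenyl}-2-methylpropan-1-one
Conditions: 2,2,6,6-tetramethylpiperidine, n-BuLi, then Et2AlCl, toluene, 0 °C (gives Et2Al(TMP), 6 equiv); 28, 0 °C → rt; aq. KNaC4H4O6 (potassium sodium tartrate)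
Reagents that add atoms: none
Why: Yamamoto epoxide-to-allylic-alcohol isomerisation, in which aluminium binds the epoxide oxygen and the amide removes a methyl proton in a cyclic syn transition state with cleavage of the tertiary C–O bond; the C–O bond at the stereocentre is untouched, so R is retained (the excess allows for enolisation of the aryl methyl ketone).

Step 17
Reactants: 29 the penta-MOM allylic alcohol
Product: 30 1-{3-[(3-acetyl-2,4-dihydroxy-6-methoxy-5-methylphenyl)methyl]-2,4,6-trihydroxy-5-[(2R)-2-hydroxy-3-methylbut-3-en-1-yl]phenyl}-2-methylpropan-1-one (CNP0162925.1)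
Conditions: HCl (3 M), MeOH, rt
Reagents that add atoms: none
Why: acid-catalysed acetal exchange with methanol removes the five aryl MOM groups under conditions too mild to ionise the secondary allylic alcohol or protonate the 1,1-disubstituted alkene.

**Compound list**

1 | 2,6-dimethoxytoluene | Cc1c(OC)cccc1OC | starting material
2 | 2-(3,5-dimethoxy-4-methylphenyl)-4,4,5,5-tetramethyl-1,3,2-dioxaborolane | Cc1c(OC)cc(cc1OC)B1OC(C)(C)C(C)(C)O1 | intermediate
3 | 3,5-dimethoxy-4-methylphenol | Cc1c(OC)cc(O)cc1OC | intermediate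
4 | 2-bromo-3,5-dimethoxy-4-methylphenol | COc1cc(O)c(Br)c(OC)c1C | intermediate
5 | (2-bromo-3,5-dimethoxy-4-methylphenoxy)trimethylsilane | COc1cc(O[Si](C)(C)C)c(Br)c(OC)c1C | intermediate
6 | lithium 3,5-dimethoxy-4-methyl-2-(trimethylsilyl)phenolate | COc1cc([O-])c([Si](C)(C)C)c(OC)c1C.[Li+] | intermediate
7 | 3,5-dimethoxy-4-methyl-2-(trimethylsilyl)phenyl trifluoromethanesulfonate | COc1cc(OS(=O)(=O)C(F)(F)F)c([Si](C)(C)C)c(OC)c1C | intermediate
8 | 1,3,5-tris(benzyloxy)benzene | c1ccc(COc2cc(OCc3ccccc3)cc(OCc3ccccc3)c2)cc1 | starting material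
9 | N-{[2,4,6-tris(benzyloxy)phenyl]methylidene}-N-methylmethanaminium dichlorophosphate | C[N+](C)=Cc1c(OCc2ccccc2)cc(OCc2ccccc2)cc1OCc1ccccc1.[O-]P(=O)(Cl)Cl | intermediate
10 | 2,4,6-tris(benzyloxy)benzaldehyde | O=Cc1c(OCc2ccccc2)cc(OCc2ccccc2)cc1OCc1ccccc1 | intermediate
11 | 2,4,6-tris(benzyloxy)benzoic acid | OC(=O)c1c(OCc2ccccc2)cc(OCc2ccccc2)cc1OCc1ccccc1 | intermediate
12 | 3,5-dimethoxy-4-methylbenzyne (1,2-didehydro-3,5-dimethoxy-4-methylbenzene) | COC1=CC#CC(OC)=C1C | intermediate
13 | (6-hydroxy-2,4-dimethoxy-3-methylphenyl)[2,4,6-tris(benzyloxy)phenyl]methanone | COc1cc(O)c(C(=O)c2c(OCc3ccccc3)cc(OCc3ccccc3)cc2OCc2ccccc2)c(OC)c1C | intermediate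
14 | ethyl 3,5-dimethoxy-4-methyl-2-[2,4,6-tris(benzyloxy)benzoyl]phenyl carbonate | CCOC(=O)Oc1cc(OC)c(C)c(OC)c1C(=O)c1c(OCc2ccccc2)cc(OCc2ccccc2)cc1OCc1ccccc1 | intermediate
15 | 3,5-dimethoxy-4-methyl-2-{[2,4,6-tris(benzyloxy)phenyl]methyl}phenol | COc1cc(O)c(Cc2c(OCc3ccccc3)cc(OCc3ccccc3)cc2OCc2ccccc2)c(OC)c1C | intermediate
16 | 2-iodo-3,5-dimethoxy-4-methyl-6-{[2,4,6-tris(benzyloxy)phenyl]methyl}phenol | COc1c(I)c(O)c(Cc2c(OCc3ccccc3)cc(OCc3ccccc3)cc2OCc2ccccc2)c(OC)c1C | intermediate
17 | 2-iodo-3,5-dimethoxy-4-methyl-6-{[2,4,6-tris(benzyloxy)phenyl]methyl}phenyl acetate | CC(=O)Oc1c(I)c(OC)c(C)c(OC)c1Cc1c(OCc2ccccc2)cc(OCc2ccccc2)cc1OCc1ccccc1 | intermediate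
18 | tributyl(1-ethoxyethenyl)stannane | CCCC[Sn](CCCC)(CCCC)C(=C)OCC | starting material
19 | 2-(1-ethoxyethenyl)-3,5-dimethoxy-4-methyl-6-{[2,4,6-tris(benzyloxy)phenyl]methyl}phenyl acetate | CCOC(=C)c1c(OC(C)=O)c(Cc2c(OCc3ccccc3)cc(OCc3ccccc3)cc2OCc2ccccc2)c(OC)c(C)c1OC | intermediate
20 | 2-acetyl-3,5-dimethoxy-4-methyl-6-{[2,4,6-tris(benzyloxy)phenyl]methyl}phenyl acetate | CC(=O)Oc1c(C(C)=O)c(OC)c(C)c(OC)c1Cc1c(OCc2ccccc2)cc(OCc2ccccc2)cc1OCc1ccccc1 | intermediate
21 | 2-methylpropanoic acid | CC(C)C(O)=O | starting material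
22 | 2-acetyl-3,5-dimethoxy-4-methyl-6-{[2,4,6-tris(benzyloxy)-3-(2-methylpropanoyl)phenyl]methyl}phenyl acetate | CC(C)C(=O)c1c(OCc2ccccc2)cc(OCc2ccccc2)c(Cc2c(OC(C)=O)c(C(C)=O)c(OC)c(C)c2OC)c1OCc1ccccc1 | intermediate
23 | 2-acetyl-3-hydroxy-5-methoxy-4-methyl-6-{[2,4,6-trihydroxy-3-(2-methylpropanoyl)phenyl]methyl}phenyl acetate | CC(C)C(=O)c1c(O)cc(O)c(Cc2c(OC(C)=O)c(C(C)=O)c(O)c(C)c2OC)c1O | intermediate
24 | 1-{3-[(3-acetyl-2,4-dihydroxy-6-methoxy-5-methylphenyl)methyl]-2,4,6-trihydroxyphenyl}-2-methylpropan-1-one | CC(C)C(=O)c1c(O)cc(O)c(Cc2c(O)c(C(C)=O)c(O)c(C)c2OC)c1O | intermediate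
25 | 1-bromo-3-methylbut-2-ene | CC(C)=CCBr | starting material
26 | 1-{3-[(3-acetyl-2,4-dihydroxy-6-methoxy-5-methylphenyl)methyl]-2,4,6-trihydroxy-5-(3-methylbut-2-en-1-yl)phenyl}-2-methylpropan-1-one | CC(C)=CCc1c(O)c(Cc2c(O)c(C(C)=O)c(O)c(C)c2OC)c(O)c(C(=O)C(C)C)c1O | intermediate
27 | 1-{3-{[3-acetyl-6-methoxy-2,4-bis(methoxymethoxy)-5-methylphenyl]methyl}-2,4,6-tris(methoxymethoxy)-5-(3-methylbut-2-en-1-yl)phenyl}-2-methylpropan-1-one | CC(C)=CCc1c(OCOC)c(Cc2c(OCOC)c(C(C)=O)c(OCOC)c(C)c2OC)c(OCOC)c(C(=O)C(C)C)c1OCOC | intermediate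
28 | 1-{3-{[3-acetyl-6-methoxy-2,4-bis(methoxymethoxy)-5-methylphenyl]methyl}-5-{[(2R)-3,3-dimethyloxiran-2-yl]methyl}-2,4,6-tris(methoxymethoxy)phenyl}-2-methylpropan-1-one | CC1(C)O[C@@H]1Cc1c(OCOC)c(Cc2c(OCOC)c(C(C)=O)c(OCOC)c(C)c2OC)c(OCOC)c(C(=O)C(C)C)c1OCOC | intermediate
29 | 1-{3-{[3-acetyl-6-methoxy-2,4-bis(methoxymethoxy)-5-methylphenyl]methyl}-5-[(2R)-2-hydroxy-3-methylbut-3-en-1-yl]-2,4,6-tris(methoxymethoxy)phenyl}-2-methylpropan-1-one | C=C(C)[C@H](O)Cc1c(OCOC)c(Cc2c(OCOC)c(C(C)=O)c(OCOC)c(C)c2OC)c(OCOC)c(C(=O)C(C)C)c1OCOC | intermediate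
30 | 1-{3-[(3-acetyl-2,4-dihydroxy-6-methoxy-5-methylphenyl)methyl]-2,4,6-trihydroxy-5-[(2R)-2-hydroxy-3-methylbut-3-en-1-yl]phenyl}-2-methylpropan-1-one | C=C(C)[C@H](O)Cc1c(O)c(Cc2c(O)c(C(C)=O)c(O)c(C)c2OC)c(O)c(C(=O)C(C)C)c1O | target

**Step count and risks**

Total: 17 steps. Longest linear sequence: 15 steps (steps 1–3 and 6–17).

Most likely to fail:

1. Step 6. The B1 aryl anion may be protonated before the 1,3-acyl shift, which the two ortho benzyloxy groups of the acid slow down, so that only O-arylation results. The electron-rich carboxylate may also lose CO2 at 125 °C, and the product phenoxide may be arylated further. Fallback, from 4 and 11 back to 13: phenol 4 is protected with MOMCl and i-Pr2NEt as 2-bromo-3,5-dimethoxy-1-(methoxymethoxy)-4-methylbenzene F1. Bromine–lithium exchange with n-BuLi in THF at −78 °C gives [2,4-dimethoxy-6-(methoxymethoxy)-3-methylphenyl]lithium F2. This is added to 2,4,6-tris(benzyloxy)benzoyl chloride F3, made from 11 with (COCl)2 and catalytic DMF. The tetra-ortho-substituted ketone [2,4-dimethoxy-6-(methoxymethoxy)-3-methylphenyl][2,4,6-tris(benzyloxy)phenyl]methanone F4 should resist a second addition, and dilute HCl in MeOH removes the MOM group to give 13.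

2. Step 13. Alkylation on oxygen, or on already substituted ring carbons with loss of aromaticity, may outrun alkylation at the free ring A carbon, and the aqueous base may cleave and recombine the methylene bridge. Fallback, from 24 back to 27: allylation with allyl methyl carbonate and catalytic Pd(PPh3)4 in THF, where O-allyl ethers of these acidic phenols re-ionise and the C-allyl product accumulates, gives 1-{3-[(3-acetyl-2,4-dihydroxy-6-methoxy-5-methylphenyl)methyl]-2,4,6-trihydroxy-5-(prop-2-en-1-yl)phenyl}-2-methylpropan-1-one F5. NaH and MOMCl in DMF convert it into its pentakis(methoxymethyl) ether F6. Cross-metathesis with excess 2-methyl-2-butene and the second-generation Grubbs catalyst RuCl2(=CHPh)(PCy3)(H2IMes) in CH2Cl2 at 40 °C turns the allyl group into the prenyl group of 27.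

3. Step 16. The aluminium amide may be consumed by enolisation of, or addition to, the two aryl ketones. It may instead remove a benzylic proton and open the epoxide in the wrong direction, or the Lewis-acidic aluminium may open the epoxide with participation of an ortho acetal oxygen. Fallback, from 27 back to 29, which bypasses the epoxide: oxidative cleavage of the prenyl olefin with catalytic K2OsO4·2H2O, NaIO4 and 2,6-lutidine in dioxane–water gives 2-{3-{[3-acetyl-6-methoxy-2,4-bis(methoxymethoxy)-5-methylphenyl]methyl}-2,4,6-tris(methoxymethoxy)-5-(2-methylpropanoyl)phenyl}acetaldehyde F7. Nozaki–Hiyama–Kishi addition of 2-bromopropene with CrCl2 and catalytic NiCl2 in DMF, which selects the aldehyde over the hindered ketones and does not enolise it, gives the racemic form of 29, racemic pentakis-MOM allylic alcohol F8. Dess–Martin periodinane oxidises it to 1-{3-{[3-acetyl-6-methoxy-2,4-bis(methoxymethoxy)-5-methylphenyl]methyl}-2,4,6-tris(methoxymethoxy)-5-(2-methylpropanoyl)phenyl}-3-methylbut-3-en-2-one F9. Reduction with (S)-2-methyl-CBS-oxazaborolidine and catecholborane in toluene at −78 °C, with the isopropenyl group acting as the larger substituent, should return the R alcohol 29.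

**Further compounds**

F1 | step 6 | 2-bromo-3,5-dimethoxy-1-(methoxymethoxy)-4-methylbenzene | COCOc1cc(OC)c(C)c(OC)c1Br
F2 | step 6 | [2,4-dimethoxy-6-(methoxymethoxy)-3-methylphenyl]lithium | [Li]c1c(OCOC)cc(OC)c(C)c1OC
F3 | step 6 | 2,4,6-tris(benzyloxy)benzoyl chloride | ClC(=O)c1c(OCc2ccccc2)cc(OCc2ccccc2)cc1OCc1ccccc1
F4 | step 6 | [2,4-dimethoxy-6-(methoxymethoxy)-3-methylphenyl][2,4,6-tris(benzyloxy)phenyl]methanone | COCOc1cc(OC)c(C)c(OC)c1C(=O)c1c(OCc2ccccc2)cc(OCc2ccccc2)cc1OCc1ccccc1
F5 | step 13 | 1-{3-[(3-acetyl-2,4-dihydroxy-6-methoxy-5-methylphenyl)methyl]-2,4,6-trihydroxy-5-(prop-2-en-1-yl)phenyl}-2-methylpropan-1-one | C=CCc1c(O)c(Cc2c(O)c(C(C)=O)c(O)c(C)c2OC)c(O)c(C(=O)C(C)C)c1O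
F6 | step 13 | 1-{3-{[3-acetyl-6-methoxy-2,4-bis(methoxymethoxy)-5-methylphenyl]methyl}-2,4,6-tris(methoxymethoxy)-5-(prop-2-en-1-yl)phenyl}-2-methylpropan-1-one | C=CCc1c(OCOC)c(Cc2c(OCOC)c(C(C)=O)c(OCOC)c(C)c2OC)c(OCOC)c(C(=O)C(C)C)c1OCOC
F7 | step 16 | 2-{3-{[3-acetyl-6-methoxy-2,4-bis(methoxymethoxy)-5-methylphenyl]methyl}-2,4,6-tris(methoxymethoxy)-5-(2-methylpropanoyl)phenyl}acetaldehyde | O=CCc1c(OCOC)c(Cc2c(OCOC)c(C(C)=O)c(OCOC)c(C)c2OC)c(OCOC)c(C(=O)C(C)C)c1OCOC
F8 | step 16 | racemic 1-{3-{[3-acetyl-6-methoxy-2,4-bis(methoxymethoxy)-5-methylphenyl]methyl}-5-(2-hydroxy-3-methylbut-3-en-1-yl)-2,4,6-tris(methoxymethoxy)phenyl}-2-methylpropan-1-one | C=C(C)C(O)Cc1c(OCOC)c(Cc2c(OCOC)c(C(C)=O)c(OCOC)c(C)c2OC)c(OCOC)c(C(=O)C(C)C)c1OCOC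
F9 | step 16 | 1-{3-{[3-acetyl-6-methoxy-2,4-bis(methoxymethoxy)-5-methylphenyl]methyl}-2,4,6-tris(methoxymethoxy)-5-(2-methylpropanoyl)phenyl}-3-methylbut-3-en-2-one | C=C(C)C(=O)Cc1c(OCOC)c(Cc2c(OCOC)c(C(C)=O)c(OCOC)c(C)c2OC)c(OCOC)c(C(=O)C(C)C)c1OCOC
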